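**Strategy.** Everything rests on opening the benzene ring of the phthalide (C3a, C4, C5, C6, C7, C7a) at the C3a–C7a bond. Because C1, C7a, C7, C6, C5, C4, C3a and C3 then form one carbon chain carrying oxygen at C1, C7, C5 and C3, an amine-triggered intramolecular aldol condensation of an open diketo-dioxinone forms that bond, closes the carbocycle and aromatises it in one operation, with every substituent already in place. The precursor is an (S)-α-silyloxy diketo-dioxinone whose acetonide masks C1 and the C7 oxygen and whose side chain hides the 1,4-diketone as a 2,5-dialkylfuran; it is made by acylating a keto-dioxinone dianion with an auxiliary-derived (S)-2-silyloxy Weinreb amide.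

Key step: step 8

Remark on the chemistry: the oxygen-bearing stereocentre is (S) in every compound from 9 to 24 (priorities O > acyl or aryl carbon > CH2 > H). The nine-methylene tether between C3 and the furan follows from the C11 bromo acid. The silyl ether is put on after the Weinreb amide is made, because the free α-hydroxyl assists the aluminium-mediated transamination. Compound 5, the Davis oxaziridine and N,O-dimethylhydroxylamine hydrochloride are taken as commercial.

**Route**

Step 1
Reactants: 1 2-methylfuran; 2 11-bromoundecanoic acid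
Product: 4 11-(5-methylfuran-2-yl)undecanoic acid, via 5-methyl-2-furyllithium 3 (not isolated)
Conditions: 1 (2.5 equiv), n-BuLi (2.3 equiv), THF, 0 °C to rt; then 2 (1 equiv), THF/DMPU, −78 °C to rt; dilute aq. HCl to pH 3
Reagents that add atoms: none
Why: Alkylation of an aryllithium by a primary bromide (SN2): the first equivalent of 3 only converts the acid into its lithium carboxylate, which is too poor an electrophile to compete below room temperature, so the second equivalent should displace bromide at C11, and DMPU speeds that substitution.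

Step 2
Reactants: 4 11-(5-methylfuran-2-yl)undecanoic acid; 5 (S)-4-benzyl-1,3-oxazolidin-2-one
Product: 7 (4S)-4-benzyl-3-[11-(5-methylfuran-2-yl)undecanoyl]-1,3-oxazolidin-2-one, via mixed pivalic anhydride 6 (not isolated)
Conditions: PivCl, Et3N, THF, −20 °C; then 5, LiCl, −20 °C to rt
Reagents that add atoms: none
Why: N-Acylation of the oxazolidinone by the mixed pivalic anhydride method (LiCl/Et3N variant): the lithium-activated N–H attacks the unhindered acyl group of 6, the tert-butyl carbonyl being shielded.

Step 3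
Reactants: 7 (4S)-4-benzyl-3-[11-(5-methylfuran-2-yl)undecanoyl]-1,3-oxazolidin-2-one
Product: 9 (4S)-4-benzyl-3-[(2S)-2-hydroxy-11-(5-methylfuran-2-yl)undecanoyl]-1,3-oxazolidin-2-one, via sodium Z-enolate 8 (not isolated)
Conditions: NaHMDS, THF, −78 °C; then 2-(phenylsulfonyl)-3-phenyloxaziridine, −78 °C; AcOH quench
Reagents that add atoms: 2-(phenylsulfonyl)-3-phenyloxaziridine (Davis oxaziridine), O=S(=O)(c1ccccc1)N1OC1c1ccccc1
Why: Electrophilic hydroxylation of a chiral imide enolate with the Davis oxaziridine: the sodium-chelated Z-enolate 8 is attacked on the face opposite the C4 benzyl group, which should set C2 as (S) (priorities OH > C(=O)N > CH2 > H), while the 2,5-dialkylfuran is inert to the oxaziridine at −78 °C.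

Step 4
Reactants: 9 (4S)-4-benzyl-3-[(2S)-2-hydroxy-11-(5-methylfuran-2-yl)undecanoyl]-1,3-oxazolidin-2-one
Product: 10 (2S)-2-hydroxy-N-methoxy-N-methyl-11-(5-methylfuran-2-yl)undecanamide
Conditions: MeNH(OMe)·HCl, AlMe3, THF/CH2Cl2, −20 to 0 °C; aq. potassium sodium tartrate work-up
Reagents that add atoms: N,O-dimethylhydroxylamine hydrochloride, CNOC.Cl
Why: Aluminium amide transamination to the Weinreb amide: the free C2 hydroxyl binds aluminium and delivers the amide nitrogen to the exocyclic carbonyl, so the auxiliary is released without ring cleavage and without enolisation of the stereocentre.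

Step 5
Reactants: 10 (2S)-2-hydroxy-N-methoxy-N-methyl-11-(5-methylfuran-2-yl)undecanamide
Product: 11 (2S)-2-[(tert-butyldimethylsilyl)oxy]-N-methoxy-N-methyl-11-(5-methylfuran-2-yl)undecanamide
Conditions: TBSCl, imidazole, DMF, rt
Reagents that add atoms: tert-butyldimethylsilyl chloride, CC(C)(C)[Si](C)(C)Cl
Why: Silyl ether formation on a secondary alcohol under imidazole catalysis, chosen over a silyl triflate so that no strong acid meets the furan.

Step 6
Reactants: 12 2,2,6-trimethyl-4H-1,3-dioxin-4-one; 13 acetyl chloride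
Product: 15 2,2-dimethyl-6-(2-oxopropyl)-4H-1,3-dioxin-4-one, via lithium dienolate 14 (not isolated)
Conditions: 12 (2 equiv), LiHMDS (2 equiv), THF, −78 °C; then 13 (1 equiv), −78 to −20 °C; aq. HCl (pH 3)
Reagents that add atoms: none
Why: γ-Acylation of a vinylogous ester enolate (crossed Claisen-type): dienolate 14 reacts with acetyl chloride at its terminal carbon, and the second equivalent of 14 deprotonates the more acidic product so that it is not acylated again.

Step 7
Reactants: 15 2,2-dimethyl-6-(2-oxopropyl)-4H-1,3-dioxin-4-one; 11 (2S)-2-[(tert-butyldimethylsilyl)oxy]-N-methoxy-N-methyl-11-(5-methylfuran-2-yl)undecanamide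
Product: 17 6-[(5S)-5-[(tert-butyldimethylsilyl)oxy]-14-(5-methylfuran-2-yl)-2,4-dioxotetradecyl]-2,2-dimethyl-4H-1,3-dioxin-4-one, via dilithium dianion 16 (not isolated)
Conditions: 15 (3 equiv), LDA (6 equiv), THF, −78 °C; then 11 (1 equiv), −78 to −40 °C; cold aq. HCl (pH 3), rapid work-up, used without chromatography
Reagents that add atoms: none
Why: Claisen-type C-acylation of a β-dicarbonyl dianion by a Weinreb amide: the terminal, more basic carbon of 16 adds to the amide carbonyl, and the chelated tetrahedral adduct persists until the acidic quench, so neither over-addition nor enolisation at the silyloxy carbon should follow.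

Step 8
Reactants: 17 6-[(5S)-5-[(tert-butyldimethylsilyl)oxy]-14-(5-methylfuran-2-yl)-2,4-dioxotetradecyl]-2,2-dimethyl-4H-1,3-dioxin-4-one
Product: 19 5-[(1S)-1-[(tert-butyldimethylsilyl)oxy]-10-(5-methylfuran-2-yl)decyl]-7-hydroxy-2,2-dimethyl-4H-1,3-benzodioxin-4-one, via cyclic aldol adduct 18 (not isolated)
Conditions: Et3N (3 equiv), CH2Cl2, 4 Å MS, rt
Reagents that add atoms: none
Why: Et3N deprotonates the CH2 between the dioxinone and the neighbouring ketone, and the extended enolate attacks through the dioxinone α-carbon (future C7a) on the ketone carbon next to the silyloxy carbon (future C3a) to give aldol adduct 18; E1cB loss of water and enolisation of the remaining ring ketone then deliver the phenol. The closest known reaction type is the amine-promoted cyclo-aromatisation of diketo-dioxinones to acetonide-protected resorcylates. The carbocycle closes in a 6-(enolexo)-exo-trig aldol, and this is the only workable closure: every other enolate–carbonyl pairing gives a four-membered ring, and Claisen-type attack on the dioxinone carbonyl is impossible because the heterocycle holds that carbonyl trans to the chain across its C=C. No new stereocentre remains, since the two transient ones in 18 vanish on aromatisation. The step needs C–C closure to outrun enolisation at the silyloxy-bearing carbon: the base is weak, the acidic protons are those of the two 1,3-dicarbonyl methylenes, and the bulky silyl ether shields the stereogenic C–H, so the (S) centre should pass through unchanged. Aromatisation makes the sequence irreversible and, as the oxygens at C5 and C7, the carboxyl carbon on C7a and the side chain on C3a are already fixed in the chain, no regiochemical question arises.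

Step 9
Reactants: 19 5-[(1S)-1-[(tert-butyldimethylsilyl)oxy]-10-(5-methylfuran-2-yl)decyl]-7-hydroxy-2,2-dimethyl-4H-1,3-benzodioxin-4-one
Product: 20 5-[(1S)-1-[(tert-butyldimethylsilyl)oxy]-10-(5-methylfuran-2-yl)decyl]-7-methoxy-2,2-dimethyl-4H-1,3-benzodioxin-4-one
Conditions: MeI, K2CO3, acetone, rt
Reagents that add atoms: iodomethane, CI
Why: Williamson ether synthesis on the only free phenol, which is acidified by the para acyl group; methylating it now means the dioxinone carbonyl will not be deactivated as a phenoxide-conjugated ester in step 10.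

Step 10
Reactants: 20 5-[(1S)-1-[(tert-butyldimethylsilyl)oxy]-10-(5-methylfuran-2-yl)decyl]-7-methoxy-2,2-dimethyl-4H-1,3-benzodioxin-4-one
Product: 23 (3S)-5,7-dimethoxy-3-[9-(5-methylfuran-2-yl)nonyl]-2-benzofuran-1(3H)-one, via free benzylic alcohol 21 (not isolated), via 7-hydroxy-5-methoxyphthalide 22 (not isolated)
Conditions: TBAF, THF, 0 °C to rt; then MeI (excess), rt
Reagents that add atoms: iodomethane, CI
Why: Fluoride-mediated desilylation followed by intramolecular transesterification and Williamson methylation: the C3 alkoxide of 21 adds 5-exo-trig to the dioxinone carbonyl, the tetrahedral intermediate expels the hemiketal oxygen as acetone plus the C7 phenoxide of 22, which MeI then methylates, and C3 keeps its (S) configuration because its C–O bond is never broken.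

Step 11
Reactants: 23 (3S)-5,7-dimethoxy-3-[9-(5-methylfuran-2-yl)nonyl]-2-benzofuran-1(3H)-one
Product: 24 CJ-13,015, (3S)-3-(10,13-dioxotetradecyl)-5,7-dimethoxy-2-benzofuran-1(3H)-one
Conditions: AcOH/H2O (3:1), H2SO4 (cat.), 100 °C
Reagents that add atoms: water, O
Why: Acid-catalysed hydrolytic opening of a 2,5-dialkylfuran (reverse Paal–Knorr reaction) releases the 1,4-diketone, while the phthalide, the aryl methyl ethers and C3 should be untouched because a cation at C3 would be meta to both methoxy groups and ortho to the lactone carbonyl.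

**Compound list**

1 | 2-methylfuran | Cc1ccco1 | starting material
2 | 11-bromoundecanoic acid | OC(=O)CCCCCCCCCCBr | starting material
3 | 5-methyl-2-furyllithium | [Li]c1ccc(C)o1 | intermediate
4 | 11-(5-methylfuran-2-yl)undecanoic acid | Cc1ccc(CCCCCCCCCCC(=O)O)o1 | intermediate
5 | (S)-4-benzyl-1,3-oxazolidin-2-one | O=C1OC[C@H](Cc2ccccc2)N1 | starting material
6 | 11-(5-methylfuran-2-yl)undecanoic pivalic anhydride | CC(C)(C)C(=O)OC(=O)CCCCCCCCCCc1ccc(C)o1 | intermediate
7 | (4S)-4-benzyl-3-[11-(5-methylfuran-2-yl)undecanoyl]-1,3-oxazolidin-2-one | O=C1OC[C@H](Cc2ccccc2)N1C(=O)CCCCCCCCCCc3ccc(C)o3 | intermediate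
8 | sodium Z-enolate of 7 | [Na]O/C(=C\CCCCCCCCCc1ccc(C)o1)N1[C@@H](Cc2ccccc2)COC1=O | intermediate
9 | (4S)-4-benzyl-3-[(2S)-2-hydroxy-11-(5-methylfuran-2-yl)undecanoyl]-1,3-oxazolidin-2-one | O=C1OC[C@H](Cc2ccccc2)N1C(=O)[C@@H](O)CCCCCCCCCc3ccc(C)o3 | intermediate
10 | (2S)-2-hydroxy-N-methoxy-N-methyl-11-(5-methylfuran-2-yl)undecanamide | CON(C)C(=O)[C@@H](O)CCCCCCCCCc1ccc(C)o1 | intermediate
11 | (2S)-2-[(tert-butyldimethylsilyl)oxy]-N-methoxy-N-methyl-11-(5-methylfuran-2-yl)undecanamide | CON(C)C(=O)[C@H](CCCCCCCCCc1ccc(C)o1)O[Si](C)(C)C(C)(C)C | intermediate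
12 | 2,2,6-trimethyl-4H-1,3-dioxin-4-one | CC1=CC(=O)OC(C)(C)O1 | starting material
13 | acetyl chloride | CC(=O)Cl | starting material
14 | lithium dienolate of 12 (4-lithiooxy-2,2-dimethyl-6-methylene-6H-1,3-dioxine) | C=C1C=C(O[Li])OC(C)(C)O1 | intermediate
15 | 2,2-dimethyl-6-(2-oxopropyl)-4H-1,3-dioxin-4-one | CC(=O)CC1=CC(=O)OC(C)(C)O1 | intermediate
16 | dilithium dianion of 15 | C=C(O[Li])C=C1C=C(O[Li])OC(C)(C)O1 | intermediate
17 | 6-[(5S)-5-[(tert-butyldimethylsilyl)oxy]-14-(5-methylfuran-2-yl)-2,4-dioxotetradecyl]-2,2-dimethyl-4H-1,3-dioxin-4-one | CC1(C)OC(=O)C=C(CC(=O)CC(=O)[C@H](CCCCCCCCCc2ccc(C)o2)O[Si](C)(C)C(C)(C)C)O1 | intermediate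
18 | cyclic aldol adduct, 5-[(1S)-1-[(tert-butyldimethylsilyl)oxy]-10-(5-methylfuran-2-yl)decyl]-5-hydroxy-2,2-dimethyl-4a,5-dihydro-4H-1,3-benzodioxine-4,7(6H)-dione (C4a and C5 undefined) | CC1(C)OC(=O)C2C(=CC(=O)CC2(O)[C@H](CCCCCCCCCc3ccc(C)o3)O[Si](C)(C)C(C)(C)C)O1 | intermediate
19 | 5-[(1S)-1-[(tert-butyldimethylsilyl)oxy]-10-(5-methylfuran-2-yl)decyl]-7-hydroxy-2,2-dimethyl-4H-1,3-benzodioxin-4-one | CC1(C)OC(=O)c2c(O1)cc(O)cc2[C@H](CCCCCCCCCc3ccc(C)o3)O[Si](C)(C)C(C)(C)C | intermediate
20 | 5-[(1S)-1-[(tert-butyldimethylsilyl)oxy]-10-(5-methylfuran-2-yl)decyl]-7-methoxy-2,2-dimethyl-4H-1,3-benzodioxin-4-one | CC1(C)OC(=O)c2c(O1)cc(OC)cc2[C@H](CCCCCCCCCc3ccc(C)o3)O[Si](C)(C)C(C)(C)C | intermediate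
21 | 5-[(1S)-1-hydroxy-10-(5-methylfuran-2-yl)decyl]-7-methoxy-2,2-dimethyl-4H-1,3-benzodioxin-4-one (formed as its alkoxide) | CC1(C)OC(=O)c2c(O1)cc(OC)cc2[C@H](CCCCCCCCCc3ccc(C)o3)O | intermediate
22 | (3S)-7-hydroxy-5-methoxy-3-[9-(5-methylfuran-2-yl)nonyl]-2-benzofuran-1(3H)-one (formed as its phenoxide) | COc1cc(O)c2c(c1)[C@H](CCCCCCCCCc3ccc(C)o3)OC2=O | intermediate
23 | (3S)-5,7-dimethoxy-3-[9-(5-methylfuran-2-yl)nonyl]-2-benzofuran-1(3H)-one | COc1cc(OC)c2c(c1)[C@H](CCCCCCCCCc3ccc(C)o3)OC2=O | intermediate
24 | CJ-13,015, (3S)-3-(10,13-dioxotetradecyl)-5,7-dimethoxy-2-benzofuran-1(3H)-one | COc1cc(OC)c2c(c1)[C@H](CCCCCCCCCC(=O)CCC(C)=O)OC2=O | target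

**Step count**

Total steps: 11. Longest linear sequence: 10 steps (steps 1–5 and 7–11); step 6 is a one-step side branch.

**Steps most likely to fail**

1. Step 8. The ring closure may be slow at the ketone flanked by the bulky silyloxy carbon, which would leave time for loss of configuration at that carbon or for decomposition of the dioxinone. The fallback sets out from 17 and closes the ring from an open triketo ester instead of from the intact dioxinone. Heating 17 in toluene/MeOH at 100–110 °C should expel acetone and give an acylketene that methanol traps as methyl (8S)-8-[(tert-butyldimethylsilyl)oxy]-17-(5-methylfuran-2-yl)-3,5,7-trioxoheptadecanoate F1. Its more nucleophilic β-keto ester carbon should cyclise and aromatise with Cs2CO3 in MeOH (or a pH 9 buffer) to methyl 2-[(1S)-1-[(tert-butyldimethylsilyl)oxy]-10-(5-methylfuran-2-yl)decyl]-4,6-dihydroxybenzoate F2. Double methylation (MeI, K2CO3, DMF) should give methyl 2-[(1S)-1-[(tert-butyldimethylsilyl)oxy]-10-(5-methylfuran-2-yl)decyl]-4,6-dimethoxybenzoate F3. TBAF in THF should then free the alkoxide, which lactonises onto the methyl ester, and the route is rejoined at 23.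

2. Step 7. Addition of the soft dianion to the hindered, α-branched Weinreb amide may be sluggish, proton transfer may compete with C–C bond formation, and the sensitive product may cyclise uncontrolled during work-up. The fallback sets out from 11 and replaces the acylation by an aldol addition followed by oxidation. Reduction with i-Bu2AlH (THF, −78 °C) should give (2S)-2-[(tert-butyldimethylsilyl)oxy]-11-(5-methylfuran-2-yl)undecanal F4, used crude. Addition of dianion 16 at −78 °C should give 6-[(5S)-5-[(tert-butyldimethylsilyl)oxy]-4-hydroxy-14-(5-methylfuran-2-yl)-2-oxotetradecyl]-2,2-dimethyl-4H-1,3-dioxin-4-one F5 as a carbinol epimer mixture of no consequence. Oxidation with Dess–Martin periodinane buffered with NaHCO3 (CH2Cl2, 0 °C) should return the route to 17.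

3. Step 11. Hydrolysis of the furan is an equilibrium that may stop short, and prolonged hot acid may cause intramolecular aldol condensation of the liberated 1,4-diketone. The fallback sets out from 23 and opens the furan oxidatively. mCPBA (1 equiv, CH2Cl2, 0 °C) should give (3S)-3-[(11Z)-10,13-dioxotetradec-11-en-1-yl]-5,7-dimethoxy-2-benzofuran-1(3H)-one F6. Reduction of the ene-dione C=C with Zn in AcOH at rt should then arrive at 24.

**Further compounds**

F1 | step 8 | methyl (8S)-8-[(tert-butyldimethylsilyl)oxy]-17-(5-methylfuran-2-yl)-3,5,7-trioxoheptadecanoate | COC(=O)CC(=O)CC(=O)CC(=O)[C@H](CCCCCCCCCc1ccc(C)o1)O[Si](C)(C)C(C)(C)C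
F2 | step 8 | methyl 2-[(1S)-1-[(tert-butyldimethylsilyl)oxy]-10-(5-methylfuran-2-yl)decyl]-4,6-dihydroxybenzoate | COC(=O)c1c(O)cc(O)cc1[C@H](CCCCCCCCCc2ccc(C)o2)O[Si](C)(C)C(C)(C)C
F3 | step 8 | methyl 2-[(1S)-1-[(tert-butyldimethylsilyl)oxy]-10-(5-methylfuran-2-yl)decyl]-4,6-dimethoxybenzoate | COC(=O)c1c(OC)cc(OC)cc1[C@H](CCCCCCCCCc2ccc(C)o2)O[Si](C)(C)C(C)(C)C
F4 | step 7 | (2S)-2-[(tert-butyldimethylsilyl)oxy]-11-(5-methylfuran-2-yl)undecanal | O=C[C@H](CCCCCCCCCc1ccc(C)o1)O[Si](C)(C)C(C)(C)C
F5 | step 7 | 6-[(5S)-5-[(tert-butyldimethylsilyl)oxy]-4-hydroxy-14-(5-methylfuran-2-yl)-2-oxotetradecyl]-2,2-dimethyl-4H-1,3-dioxin-4-one | CC1(C)OC(=O)C=C(CC(=O)CC(O)[C@H](CCCCCCCCCc2ccc(C)o2)O[Si](C)(C)C(C)(C)C)O1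
F6 | step 11 | (3S)-3-[(11Z)-10,13-dioxotetradec-11-en-1-yl]-5,7-dimethoxy-2-benzofuran-1(3H)-one | COc1cc(OC)c2c(c1)[C@H](CCCCCCCCCC(=O)/C=C\C(C)=O)OC2=O
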